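## Structural features

The target (23) consists of two identical 3-(2-methylbut-3-en-2-yl)-1H-indol-5-yl units, indole A and indole B, joined through a C10 hydrocarbon core: a 1,4-dimethylcyclohex-3-ene (ring C) that carries indole A directly on C2 and indole B through an (E)-ethenyl bridge on C1 (ring C is numbered C1 quaternary, C2 methine, C3=C4(CH3), C5, C6 throughout). The two stereocentres, quaternary C1 and tertiary C2, are adjacent; both are R in the target, with indole A on C2 cis to the ethenyl bridge and trans to the methyl group on C1. Ring C carries no heteroatom, so nothing on the core can direct bond formation or stereocontrol, and the two identical halves are attached in two different ways (aryl–C(sp3) and aryl–vinyl); this is where the real difficulty lies. Fragile features are the two free indole N–H groups and nucleophilic indole C2 positions, the two 1,1-dimethylallyl groups (acid-labile, and their terminal alkenes compete in any olefin chemistry), the benzylic and allylic C2–H of ring C, and the trisubstituted C3=C4 alkene, which acid would move into conjugation with indole A. Formally the molecule is the endo [4+2] homodimer of a 5-(3-methylbuta-1,3-dienyl)indole, which is the reading most chemists would follow first. The key step exploits another reading of the C1–C2 bond of ring C: C2 is an aryl-substituted allylic carbon (C2–C3=C4), that is, the branched terminus of an aryl allyl electrophile, and C1 stands α to the bridge carbon, which can be carried as a formyl group, so that C1 can act as an enamine carbon. In one sentence, the route is an enantioconvergent iridium/amine dual-catalytic α-allylation of the achiral aldehyde 13 with the racemic indolyl vinyl carbinol 10.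

## Logic of the disconnections

23 from 22. The two N–H bonds are traced back to N–S bonds. Free indoles would be allylated, methylated or metalated in steps 7, 9 and 13, so both are carried as sulfonamides. There is no gain in skeleton; the gain is that the indoles become spectators. The forward step must cleave two sulfonamides with base only, because acid or dissolving metal would endanger four alkenes.

22 from 17 and 20. The C=C bond of the ethenyl bridge is cut, between the carbon on C1 and the benzylic carbon of indole B. This is the only cut that separates the two indole halves while leaving both stereocentres in one fragment, and it turns the bridge carbon into a formyl group on C1. The gain is a mono-indole core and a simple benzylic phosphonate. The forward step must be E-selective on a neopentyl aldehyde; epimerisation is excluded because 17 has no α-hydrogen.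

20 from 19, 18 and 9. The C–P bond, then the C–Br bond, then the benzylic C–H bond (aldehyde oxidation level) are cut. This returns indole B to 9, which also serves indole A, so one building block feeds both halves. The forward steps must be neutral or mild because of the 1,1-dimethylallyl group.

17 from 15 (through 16). The C1–CH3 bond is cut. The formyl group makes C1 an enolate carbon, and the aryl group on C2 sends the electrophile to the opposite face, which is exactly the relationship of the target (methyl trans, bridge carbon cis to indole A). The gain is that the quaternary stereocentre is reduced to a tertiary carbon whose configuration does not matter, so only C2 needs absolute control. Placing this methyl group on the aldehyde partner of the key step instead would make the quaternary centre depend on the E/Z ratio of an α,α-dialkyl enamine, which is not defined. The forward step demands C- over O-alkylation and high anti selectivity.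

15 from 14. The ring alkene C3=C4 is cut. A trisubstituted cyclohexene is a favourable ring-closing metathesis product, and both alkene partners arrive with the components of the key step. The gain is that ring C becomes an acyclic aldehyde with two terminal alkenes. The forward step must close the ring faster than the hindered 1,1-dimethylallyl alkene enters metathesis.

14 from 10 and 13 (key disconnection). The C1–C2 bond of ring C (C2–C3 of 14) is cut, the bond between the two stereocentres. C2 is an aryl-substituted allylic carbon and C1 is α to a formyl group, so the bond is the union of an aryl π-allyl electrophile with an enamine. The gain is the largest of the route: a compound that holds every carbon of ring C and its absolute configuration falls back to a racemic alcohol and an achiral C7 aldehyde. The forward step must be enantioconvergent, branched-selective, and compatible with the sulfonyl indole and three isolated alkenes.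

10 from 9. The bond between the carbinol carbon and the vinyl group is cut. The forward step is a simple vinyl addition; the racemate suffices.

13 from 12 and 11. The formyl group is traced back to an ester, and the C=CH2 bond to a ketone. The forward steps need chemoselectivity for ketone over ester and a reduction that stops at the aldehyde.

9 from 7, 4, 1 and 2. The N–S bond, the C5–CHO bond and the bond from indole C3 to the quaternary carbon of the 1,1-dimethylallyl group are cut in turn. The hindered quaternary benzylic carbon is installed once, at the start, on a cheap indole. The forward step must give branched (reverse-prenyl) regiochemistry and C3 rather than N attack.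

## Other disconnections considered

Alternative 1: Both ring bonds C1–C2 and C5–C6 are cut in a retro-[4+2] sense, and the forward key step is the thermal Diels–Alder dimerisation of 5-[(1E)-3-methylbuta-1,3-dien-1-yl]-3-(2-methylbut-3-en-2-yl)-1H-indole A1. This is the first idea and the shortest on paper. The hydrocarbon diene offers no polar group for a chiral catalyst to bind, so the constitution of 23 would be expected only as a racemate. Either alkene of A1 can act as dienophile and endo/exo control rests on weak secondary interactions, so isomer mixtures are to be expected. The single enantiomer would need a resolution, which the chosen plan avoids by fixing C2 with a catalyst.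

Alternative 2: The same two ring bonds are cut, but as a cross-[4+2] reaction of the N-tosyl diene A2 with methacrolein under a chiral oxazaborolidinium Lewis acid, which would give 17 directly and save about three steps. The ground against it is mechanistic. α-Substituted acroleins tend to place the formyl group exo, which would lead to the C1 epimer A3; the cis relationship of indole A and the bridge would then rest on an endo/exo preference that is hard to predict for an acyclic 1-aryl diene. The electron-rich aryl diene and the 1,1-dimethylallyl group must also survive a strong Lewis acid. In the chosen plan C2 is set by a π-allyl iridium catalyst whose selectivity is largely independent of the substrate, and C1 by steric anti-alkylation. The acrolein variant of this cycloaddition is kept as the fallback for step 7.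

Alternative 3: The C1–C2 bond is cut in the sense of a [3,3] shift. The forward key step is the Ireland–Claisen rearrangement of the (Z)-silyl ketene acetal of the (1R,2E)-allylic ester A4 through a chair transition state. It would form the C1–C2 bond, both stereocentres and the (E)-ethenyl bridge in one step and give acid A5. The stereochemical logic is sound (chirality transfer from one carbinol centre, with the quaternary centre defined by a fixed alkene geometry). The carboxyl carbon, however, arrives at the wrong oxidation level for C3 and needs about four further steps before ring C can be closed by metathesis. The alcohol half of A4 needs a stereodefined trisubstituted alkene and an enantioselective reduction, and the result depends on a clean ketene acetal geometry. The longest linear sequence would be about five steps longer than in the chosen plan.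

Key step: step 7

Abbreviation: TsInd = 3-(2-methylbut-3-en-2-yl)-1-(4-methylbenzenesulfonyl)-1H-indol-5-yl.

Assumption: the (S)-configured iridium ligand is taken to give the 3R product in step 7; should the sense of induction be the opposite, the equally available (R)-ligand is used and nothing else in the route changes.

## Route

Step 1
Reactants: 1 5-bromo-1H-indole; 2 tert-butyl (2-methylbut-3-en-2-yl) carbonate
Product: 4 5-bromo-3-(2-methylbut-3-en-2-yl)-1H-indole, via potassium triethyl(5-bromoindol-1-yl)borate 3 (not isolated)
Conditions: [Ir(cod)Cl]2 (2.5 mol %), racemic BINOL-derived phosphoramidite ligand (10 mol %), KOtBu (1.1 equiv), Et3B (1.1 equiv), THF, 25 °C; then H2O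
Reagents that add atoms: none
Why: Iridium-catalysed allylic substitution with an indole C-nucleophile: the monovalent iridium catalyst ionises 2 to a 1,1-dimethylallyl complex of trivalent iridium, which borate 3 (nitrogen blocked by Et3B) attacks through C3 at the more substituted allyl terminus, the branched sense normal for iridium. Loss of CO2 and tert-butoxide is irreversible, C3–H to N–H tautomerisation restores the indole, and the C5–Br bond is inert to iridium.

Step 2
Reactants: 4 5-bromo-3-(2-methylbut-3-en-2-yl)-1H-indole
Product: 7 3-(2-methylbut-3-en-2-yl)-1H-indole-5-carbaldehyde, via potassium indol-1-ide 5 (not isolated), via 5-lithio potassium indol-1-ide 6 (not isolated)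
Conditions: KH (1.1 equiv), THF, 0 °C; t-BuLi (2.1 equiv), −78 °C; DMF, −78 → 0 °C; then H2O
Reagents that add atoms: N,N-dimethylformamide CN(C)C=O
Why: Bromine–lithium exchange followed by formylation with DMF (Bouveault aldehyde synthesis). Removing N–H first as the potassium salt 5 prevents protonation of aryllithium 6, exchange at −78 °C outpaces deprotonation at indole C2, and the isolated terminal alkene is inert to t-BuLi at this temperature.

Step 3
Reactants: 7 3-(2-methylbut-3-en-2-yl)-1H-indole-5-carbaldehyde
Product: 9 3-(2-methylbut-3-en-2-yl)-1-(4-methylbenzenesulfonyl)indole-5-carbaldehyde, via sodium indol-1-ide 8 (not isolated)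
Conditions: NaH (1.2 equiv), THF/DMF, 0 °C; TsCl, 0 → 25 °C
Reagents that add atoms: 4-methylbenzenesulfonyl chloride Cc1ccc(S(=O)(=O)Cl)cc1
Why: N-Sulfonylation of the indolide; the aldehyde is not enolisable and survives NaH. The tosyl group lowers the nucleophilicity of the indole for steps 7, 9 and 13 and is removed by hydroxide at the end.

Step 4
Reactants: 9 3-(2-methylbut-3-en-2-yl)-1-(4-methylbenzenesulfonyl)indole-5-carbaldehyde
Product: 10 racemic 1-(TsInd)prop-2-en-1-ol
Conditions: CH2=CHMgBr (1.2 equiv), THF, −78 °C; then H2O
Reagents that add atoms: vinylmagnesium bromide C=C[Mg]Br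
Why: Grignard 1,2-addition to an aryl aldehyde, faster at −78 °C than attack on the sulfonamide. The carbinol is made racemic on purpose because step 7 is enantioconvergent.

Step 5
Reactants: 11 methyl 5-oxohexanoate
Product: 12 methyl 5-methylhex-5-enoate
Conditions: Ph3PCH3Br (1.2 equiv), KOtBu (1.15 equiv), THF, 0 → 25 °C
Reagents that add atoms: methyltriphenylphosphonium bromide C[P+](c1ccccc1)(c1ccccc1)c1ccccc1.[Br-]
Why: Wittig methylenation; the unstabilised ylide reacts with the ketone and not with the methyl ester, and no stereochemistry is involved.

Step 6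
Reactants: 12 methyl 5-methylhex-5-enoate
Product: 13 5-methylhex-5-enal
Conditions: i-Bu2AlH (1.05 equiv), CH2Cl2, −78 °C; then aq Rochelle salt
Reagents that add atoms: none
Why: Partial reduction of an ester: at −78 °C the aluminium hemiacetal is stable and collapses to the aldehyde only on work-up. The 1,1-disubstituted alkene is inert, and 13 is handled as a solution because it is volatile.

Step 7
Reactants: 10 racemic 1-(TsInd)prop-2-en-1-ol; 13 5-methylhex-5-enal
Product: 14 (2R,3R)-2-(3-methylbut-3-en-1-yl)-3-(TsInd)pent-4-enal
Conditions: [Ir(cod)Cl]2 (3 mol %), (S)-4-(5H-dibenzo[b,f]azepin-5-yl)dinaphtho[2,1-d:1',2'-f][1,3,2]dioxaphosphepine (12 mol %), (S)-2-{bis[3,5-bis(trifluoromethyl)phenyl][(trimethylsilyl)oxy]methyl}pyrrolidine (15 mol %), (MeO)2P(O)OH (5 mol %), 13 (3 equiv), ClCH2CH2Cl, 25 °C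
Reagents that add atoms: none
Why: This is dual iridium/enamine catalysis, that is, iridium-catalysed asymmetric allylic substitution of a racemic branched allylic alcohol joined to amine-catalysed α-functionalisation of an aldehyde, a reaction type established for linear aldehydes and aryl vinyl carbinols. The acid promoter lets the monovalent iridium complex of the phosphoramidite–olefin ligand ionise both enantiomers of 10 to one and the same cationic π-allyl complex of trivalent iridium, while the amine condenses with 13 to its (E)-enamine; the enamine carbon attacks the aryl-bearing allyl terminus, and hydrolysis of the iminium ion releases 14 and the amine. No ring is closed in this step; it forms the C1–C2 bond of ring C and leaves in place the two alkenes that close the ring in step 8. The C3 stereocentre of 14 (C2 of ring C) is controlled by the iridium ligand alone, so the racemate of 10 is funnelled into the 3R configuration through the common π-allyl complex. The C2 stereocentre of 14 is controlled by the amine, whose diaryl(silyloxy)methyl group shields one enamine face and should give 2R, but it is not relied on because step 9 erases it. The selectivities needed are branched over linear attack, secured by iridium and the aryl substituent, and C-allylation of the enamine over attack by oxygen, by the amine nitrogen or by the indole, secured by the bulk of the amine and by the N-tosyl group that deactivates indole C2. The 1,1-dimethylallyl and isopropenyl alkenes carry no leaving group and cannot be ionised.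

Step 8
Reactants: 14 (2R,3R)-2-(3-methylbut-3-en-1-yl)-3-(TsInd)pent-4-enal
Product: 15 (1R,2R)-4-methyl-2-(TsInd)cyclohex-3-ene-1-carbaldehyde
Conditions: second-generation Grubbs catalyst (H2IMes)(PCy3)Cl2Ru=CHPh (5 mol %), CH2Cl2 (5 mM), 40 °C
Reagents that add atoms: none
Why: Ring-closing olefin metathesis, a 6-membered closure between the monosubstituted vinyl group (site of initiation) and the isopropenyl group with loss of ethene. The 1,1-dimethylallyl alkene sits next to a quaternary carbon, reacts slowly and cannot close a ring of reasonable size, so high dilution keeps it out of cross-metathesis; the aldehyde is tolerated and no stereocentre is touched.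

Step 9
Reactants: 15 (1R,2R)-4-methyl-2-(TsInd)cyclohex-3-ene-1-carbaldehyde
Product: 17 (1S,2S)-1,4-dimethyl-2-(TsInd)cyclohex-3-ene-1-carbaldehyde, via potassium enolate 16 (not isolated)
Conditions: KN(SiMe3)2 (1.05 equiv), THF, −78 °C (15 added to the base); MeI (5 equiv), −78 → −40 °C
Reagents that add atoms: iodomethane CI
Why: Enolate C-alkylation under 1,2-induction: deprotonation planarises C1, so either C1 epimer of 15 gives the same enolate 16, and MeI attacks the face opposite to the C2 aryl group, which sets the quaternary centre with methyl trans and formyl cis to indole A. KN(SiMe3)2 is too weak a base to metalate C2 of the N-tosylindole or the benzylic C2–H of ring C, and inverse addition keeps free aldehyde away from the enolate. The C2 descriptor changes from R to S only because C1 now outranks the aryl carbon; no bond at C2 is touched.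

Step 10
Reactants: 9 3-(2-methylbut-3-en-2-yl)-1-(4-methylbenzenesulfonyl)indole-5-carbaldehyde
Product: 18 (TsInd)methanol
Conditions: NaBH4, MeOH/THF, 0 °C
Reagents that add atoms: none
Why: Borohydride reduction of the aldehyde; no other group in 9 is reduced by NaBH4.

Step 11
Reactants: 18 (TsInd)methanol
Product: 19 5-(bromomethyl)-3-(2-methylbut-3-en-2-yl)-1-(4-methylbenzenesulfonyl)indole
Conditions: CBr4 (1.2 equiv), PPh3 (1.2 equiv), CH2Cl2, 0 °C
Reagents that add atoms: tetrabromomethane BrC(Br)(Br)Br
Why: Appel bromination of a primary benzylic alcohol under neutral conditions, which spares the acid-sensitive 1,1-dimethylallyl group.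

Step 12
Reactants: 19 5-(bromomethyl)-3-(2-methylbut-3-en-2-yl)-1-(4-methylbenzenesulfonyl)indole
Product: 20 diethyl [(TsInd)methyl]phosphonate
Conditions: P(OEt)3 (neat), 110 °C
Reagents that add atoms: triethyl phosphite CCOP(OCC)OCC
Why: Michaelis–Arbuzov reaction of a benzylic bromide; bromoethane distils off and drives the dealkylation.

Step 13
Reactants: 20 diethyl [(TsInd)methyl]phosphonate; 17 (1S,2S)-1,4-dimethyl-2-(TsInd)cyclohex-3-ene-1-carbaldehyde
Product: 22 3-(2-methylbut-3-en-2-yl)-5-[(1R,6R)-3,6-dimethyl-6-{(E)-2-(TsInd)ethenyl}cyclohex-2-en-1-yl]-1-(4-methylbenzenesulfonyl)indole, via sodium phosphonate carbanion 21 (not isolated)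
Conditions: NaH (1.3 equiv), 15-crown-5 (cat.), THF, 0 °C; then 17, 0 → 50 °C
Reagents that add atoms: none
Why: Horner–Wadsworth–Emmons olefination: the aryl-stabilised carbanion 21 adds reversibly to the non-enolisable aldehyde 17, and the anti oxaphosphetane, favoured by the bulk of the quaternary carbon, eliminates to the (E)-alkene. Neither stereocentre can epimerise (no α-hydrogen), and the descriptors become R,R only because the formyl carbon has turned into an ethenyl carbon.

Step 14
Reactants: 22 bis(N-tosyl) precursor named in step 13
Product: 23 3-(2-methylbut-3-en-2-yl)-5-[(1R,6R)-3,6-dimethyl-6-{(E)-2-[3-(2-methylbut-3-en-2-yl)-1H-indol-5-yl]ethenyl}cyclohex-2-en-1-yl]-1H-indole (target)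
Conditions: KOH (excess), MeOH/THF (1:1), 65 °C
Reagents that add atoms: none
Why: Nucleophilic cleavage of the two indole sulfonamides at sulfur, the indolide being a good leaving group. Alkenes and both stereocentres are inert to base, and the product should be the target with C1 and C2 of ring C both R.

## Compound list

1 | 5-bromo-1H-indole | Brc1ccc2[nH]ccc2c1 | starting material
2 | tert-butyl (2-methylbut-3-en-2-yl) carbonate | C=CC(C)(C)OC(=O)OC(C)(C)C | starting material
3 | potassium triethyl(5-bromo-1H-indol-1-yl)borate | CC[B-](CC)(CC)n1ccc2cc(Br)ccc21.[K+] | intermediate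
4 | 5-bromo-3-(2-methylbut-3-en-2-yl)-1H-indole | C=CC(C)(C)c1c[nH]c2ccc(Br)cc12 | intermediate
5 | potassium 5-bromo-3-(2-methylbut-3-en-2-yl)indol-1-ide | C=CC(C)(C)c1c[n-]c2ccc(Br)cc12.[K+] | intermediate
6 | potassium 5-lithio-3-(2-methylbut-3-en-2-yl)indol-1-ide | C=CC(C)(C)c1c[n-]c2ccc([Li])cc12.[K+] | intermediate
7 | 3-(2-methylbut-3-en-2-yl)-1H-indole-5-carbaldehyde | C=CC(C)(C)c1c[nH]c2ccc(C=O)cc12 | intermediate
8 | sodium 5-formyl-3-(2-methylbut-3-en-2-yl)indol-1-ide | C=CC(C)(C)c1c[n-]c2ccc(C=O)cc12.[Na+] | intermediate
9 | 3-(2-methylbut-3-en-2-yl)-1-(4-methylbenzenesulfonyl)indole-5-carbaldehyde | C=CC(C)(C)c1cn(S(=O)(=O)c2ccc(C)cc2)c2ccc(C=O)cc12 | intermediate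
10 | racemic 1-(TsInd)prop-2-en-1-ol | C=CC(C)(C)c1cn(S(=O)(=O)c2ccc(C)cc2)c2ccc(C(O)C=C)cc12 | intermediate
11 | methyl 5-oxohexanoate | COC(=O)CCCC(C)=O | starting material
12 | methyl 5-methylhex-5-enoate | COC(=O)CCCC(C)=C | intermediate
13 | 5-methylhex-5-enal | O=CCCCC(C)=C | intermediate
14 | (2R,3R)-2-(3-methylbut-3-en-1-yl)-3-(TsInd)pent-4-enal | O=C[C@H](CCC(C)=C)[C@@H](C=C)c1ccc2n(S(=O)(=O)c3ccc(C)cc3)cc(C(C)(C)C=C)c2c1 | intermediate
15 | (1R,2R)-4-methyl-2-(TsInd)cyclohex-3-ene-1-carbaldehyde | O=C[C@@H]1CCC(C)=C[C@H]1c1ccc2n(S(=O)(=O)c3ccc(C)cc3)cc(C(C)(C)C=C)c2c1 | intermediate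
16 | potassium [(2S)-4-methyl-2-(TsInd)cyclohex-3-en-1-ylidene]methanolate (E/Z mixture at the enolate double bond) | [K+].[O-]C=C1CCC(C)=C[C@H]1c1ccc2n(S(=O)(=O)c3ccc(C)cc3)cc(C(C)(C)C=C)c2c1 | intermediate
17 | (1S,2S)-1,4-dimethyl-2-(TsInd)cyclohex-3-ene-1-carbaldehyde | O=C[C@@]1(C)CCC(C)=C[C@H]1c1ccc2n(S(=O)(=O)c3ccc(C)cc3)cc(C(C)(C)C=C)c2c1 | intermediate
18 | (TsInd)methanol | C=CC(C)(C)c1cn(S(=O)(=O)c2ccc(C)cc2)c2ccc(CO)cc12 | intermediate
19 | 5-(bromomethyl)-3-(2-methylbut-3-en-2-yl)-1-(4-methylbenzenesulfonyl)indole | C=CC(C)(C)c1cn(S(=O)(=O)c2ccc(C)cc2)c2ccc(CBr)cc12 | intermediate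
20 | diethyl [(TsInd)methyl]phosphonate | CCOP(=O)(Cc1ccc2n(S(=O)(=O)c3ccc(C)cc3)cc(C(C)(C)C=C)c2c1)OCC | intermediate
21 | sodium (diethoxyphosphoryl)(TsInd)methanide | [Na+].CCOP(=O)([CH-]c1ccc2n(S(=O)(=O)c3ccc(C)cc3)cc(C(C)(C)C=C)c2c1)OCC | intermediate
22 | 3-(2-methylbut-3-en-2-yl)-5-[(1R,6R)-3,6-dimethyl-6-{(E)-2-(TsInd)ethenyl}cyclohex-2-en-1-yl]-1-(4-methylbenzenesulfonyl)indole | C=CC(C)(C)c1cn(S(=O)(=O)c2ccc(C)cc2)c2ccc(/C=C/[C@@]3(C)CCC(C)=C[C@H]3c3ccc4n(S(=O)(=O)c5ccc(C)cc5)cc(C(C)(C)C=C)c4c3)cc12 | intermediate
23 | 3-(2-methylbut-3-en-2-yl)-5-[(1R,6R)-3,6-dimethyl-6-{(E)-2-[3-(2-methylbut-3-en-2-yl)-1H-indol-5-yl]ethenyl}cyclohex-2-en-1-yl]-1H-indole | C=CC(C)(C)c1c[nH]c2ccc(/C=C/[C@@]3(C)CCC(C)=C[C@H]3c3ccc4[nH]cc(C(C)(C)C=C)c4c3)cc12 | target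

## Step count and least certain steps

Total steps: 14. Longest linear sequence: 9 steps (steps 1, 2, 3, 4, 7, 8, 9, 13, 14).

Step 7 (key step). The most likely failure is sluggish or incomplete ionisation of the tosylindolyl carbinol, with etherification or elimination taking over, or loss of enantioselectivity if attack occurs before the two diastereomeric allyl complexes have equilibrated. The fallback replaces allylation and metathesis by a cycloaddition. It sets out from 9. Horner–Wadsworth–Emmons reaction of 9 with diethyl (2-methylprop-2-en-1-yl)phosphonate (NaH, THF) should give 5-[(1E)-3-methylbuta-1,3-dien-1-yl]-3-(2-methylbut-3-en-2-yl)-1-(4-methylbenzenesulfonyl)indole F1 (the same compound as A2). An iminium-catalysed Diels–Alder reaction of F1 with acrolein should give the endo adduct (1S,2R)-4-methyl-2-(TsInd)cyclohex-3-ene-1-carbaldehyde F2; the catalyst is the enantiomer of 5-benzyl-2,2,3-trimethylimidazolidin-4-one hydrochloride that gives the 2R adduct, in MeCN/H2O. Deprotonation of F2 under the conditions of step 9 gives the same enolate 16, and the route is rejoined at 17.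

Step 1. The most likely failure is loss of regiocontrol: N-allylation, or attack at the unsubstituted allyl terminus to give the normal prenyl isomer. The fallback forms the same bond by cross-coupling at a pre-halogenated C3 and sets out from 1. Iodination with N-iodosuccinimide (DMF) should give 5-bromo-3-iodo-1H-indole F3, and N-tosylation (NaH, TsCl) should give 5-bromo-3-iodo-1-(4-methylbenzenesulfonyl)indole F4. A γ-selective Suzuki–Miyaura coupling with 4,4,5,5-tetramethyl-2-(3-methylbut-2-en-1-yl)-1,3,2-dioxaborolane (Pd(OAc)2, bulky dialkylbiarylphosphine, K3PO4, THF/H2O) follows; zerovalent palladium inserts into the C–I bond before the C–Br bond, and the product should be 5-bromo-3-(2-methylbut-3-en-2-yl)-1-(4-methylbenzenesulfonyl)indole F5. Bromine–lithium exchange (t-BuLi, THF, −78 °C) and DMF then give 9, where the route is rejoined.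

Step 9. The most likely failure is O-methylation or aldol self-condensation of the hindered aldehyde enolate, which would leave the quaternary centre unformed. The fallback builds the methyl group by carbenoid addition instead of enolate alkylation and sets out from 15. Silylation (Me3SiCl, Et3N, NaI, MeCN) should give trimethyl{[(2S)-4-methyl-2-(TsInd)cyclohex-3-en-1-ylidene]methoxy}silane F6. Simmons–Smith cyclopropanation (Et2Zn, CH2I2, CH2Cl2) on the face opposite to the aryl group should give trimethyl{[(3R,4S)-6-methyl-4-(TsInd)spiro[2.5]oct-5-en-1-yl]oxy}silane F7 (mixture at C1 of the spirocycle, of no consequence). Fluoride-induced ring opening (Bu4NF, THF, 0 °C) with protonation of the primary carbon then gives 17, where the route is rejoined.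

Step 13. The most likely failure is slow addition of the benzylic phosphonate carbanion to the neopentyl aldehyde, stalling at the β-hydroxyphosphonate, or erosion of E selectivity. The fallback forms the aryl–vinyl bond instead of the C=C bond and sets out from 17. Ohira–Bestmann homologation (dimethyl (1-diazo-2-oxopropyl)phosphonate, K2CO3, MeOH, 0 °C) should give 5-[(1S,6S)-6-ethynyl-3,6-dimethylcyclohex-2-en-1-yl]-3-(2-methylbut-3-en-2-yl)-1-(4-methylbenzenesulfonyl)indole F8. Hydroboration with pinacolborane catalysed by Cp2Zr(H)Cl, selective for the alkyne, should give 2-[(E)-2-{(1R,2R)-1,4-dimethyl-2-(TsInd)cyclohex-3-en-1-yl}ethenyl]-4,4,5,5-tetramethyl-1,3,2-dioxaborolane F9. Suzuki–Miyaura coupling of F9 (Pd(OAc)2, dialkylbiarylphosphine, K3PO4, THF/H2O) with 5-bromo-3-(2-methylbut-3-en-2-yl)-1-(4-methylbenzenesulfonyl)indole F5, here made from 4 by N-tosylation (NaH, TsCl), then gives 22, where the route is rejoined.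

## Further compounds

F1 | step 7 | 5-[(1E)-3-methylbuta-1,3-dien-1-yl]-3-(2-methylbut-3-en-2-yl)-1-(4-methylbenzenesulfonyl)indole | C=CC(C)(C)c1cn(S(=O)(=O)c2ccc(C)cc2)c2ccc(/C=C/C(C)=C)cc12
F2 | step 7 | (1S,2R)-4-methyl-2-(TsInd)cyclohex-3-ene-1-carbaldehyde | O=C[C@H]1CCC(C)=C[C@H]1c1ccc2n(S(=O)(=O)c3ccc(C)cc3)cc(C(C)(C)C=C)c2c1
F3 | step 1 | 5-bromo-3-iodo-1H-indole | Brc1ccc2[nH]cc(I)c2c1
F4 | step 1 | 5-bromo-3-iodo-1-(4-methylbenzenesulfonyl)indole | Cc1ccc(S(=O)(=O)n2cc(I)c3cc(Br)ccc32)cc1
F5 | step 1 | 5-bromo-3-(2-methylbut-3-en-2-yl)-1-(4-methylbenzenesulfonyl)indole | C=CC(C)(C)c1cn(S(=O)(=O)c2ccc(C)cc2)c2ccc(Br)cc12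
F6 | step 9 | trimethyl{[(2S)-4-methyl-2-(TsInd)cyclohex-3-en-1-ylidene]methoxy}silane (E/Z mixture) | C[Si](C)(C)OC=C1CCC(C)=C[C@H]1c1ccc2n(S(=O)(=O)c3ccc(C)cc3)cc(C(C)(C)C=C)c2c1
F7 | step 9 | trimethyl{[(3R,4S)-6-methyl-4-(TsInd)spiro[2.5]oct-5-en-1-yl]oxy}silane (mixture at C1) | C[Si](C)(C)OC1C[C@@]12CCC(C)=C[C@H]2c1ccc2n(S(=O)(=O)c3ccc(C)cc3)cc(C(C)(C)C=C)c2c1
F8 | step 13 | 5-[(1S,6S)-6-ethynyl-3,6-dimethylcyclohex-2-en-1-yl]-3-(2-methylbut-3-en-2-yl)-1-(4-methylbenzenesulfonyl)indole | C#C[C@@]1(C)CCC(C)=C[C@H]1c1ccc2n(S(=O)(=O)c3ccc(C)cc3)cc(C(C)(C)C=C)c2c1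
F9 | step 13 | 2-[(E)-2-{(1R,2R)-1,4-dimethyl-2-(TsInd)cyclohex-3-en-1-yl}ethenyl]-4,4,5,5-tetramethyl-1,3,2-dioxaborolane | CC1(C)OB(/C=C/[C@@]2(C)CCC(C)=C[C@H]2c2ccc3n(S(=O)(=O)c4ccc(C)cc4)cc(C(C)(C)C=C)c3c2)OC1(C)C
A1 | alternative 1 | 5-[(1E)-3-methylbuta-1,3-dien-1-yl]-3-(2-methylbut-3-en-2-yl)-1H-indole | C=CC(C)(C)c1c[nH]c2ccc(/C=C/C(C)=C)cc12
A2 | alternative 2 | 5-[(1E)-3-methylbuta-1,3-dien-1-yl]-3-(2-methylbut-3-en-2-yl)-1-(4-methylbenzenesulfonyl)indole | C=CC(C)(C)c1cn(S(=O)(=O)c2ccc(C)cc2)c2ccc(/C=C/C(C)=C)cc12
A3 | alternative 2 | (1R,2S)-1,4-dimethyl-2-(TsInd)cyclohex-3-ene-1-carbaldehyde | O=C[C@]1(C)CCC(C)=C[C@H]1c1ccc2n(S(=O)(=O)c3ccc(C)cc3)cc(C(C)(C)C=C)c2c1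
A4 | alternative 3 | (1R,2E)-3,6-dimethyl-1-(TsInd)hepta-2,6-dien-1-yl 2-(TsInd)acetate | C=CC(C)(C)c1cn(S(=O)(=O)c2ccc(C)cc2)c2ccc(CC(=O)O[C@@H](c3ccc4n(S(=O)(=O)c5ccc(C)cc5)cc(C(C)(C)C=C)c4c3)/C=C(\C)CCC(C)=C)cc12
A5 | alternative 3 | (2R,3R,4E)-3-methyl-3-(3-methylbut-3-en-1-yl)-2,5-bis(TsInd)pent-4-enoic acid | C=CC(C)(C)c1cn(S(=O)(=O)c2ccc(C)cc2)c2ccc(/C=C/[C@@](C)(CCC(C)=C)[C@@H](C(=O)O)c3ccc4n(S(=O)(=O)c5ccc(C)cc5)cc(C(C)(C)C=C)c4c3)cc12
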